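**Strategy.** The cyclohexanone ring is dissected into a two-carbon edge, the ring CH2 and the CH that carries the side chain, and the four-carbon oxygenated segment CH(epoxide)–C(CH3)(epoxide)–C(=O)–CH(O-acyl). An enantioselective Diels–Alder reaction of a (Z)-1,2-bis(silyloxy)-3-methylbutadiene, whose enediol unit maps onto the adjacent ring C=O and C–O-acyl carbons, with methyl vinyl ketone forms the CH2–CH(epoxide) and CH(O-acyl)–CH(side chain) bonds in one operation, closes the ring, sets the side-chain-bearing stereocentre and stores the ketone as an enol silane. Mitsunobu inversion with isovaleric acid, a hydroxyl-directed epoxidation, a Nozaki–Hiyama–Kishi coupling and a final singlet-oxygen ene reaction complete the target.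

Key step: step 4

Remark: the facial sense of the oxazaborolidinium catalyst in step 4 is assumed to follow the accepted model for coordinated enones; the (S)-configured catalyst is written, and its mirror image would be taken if the sense were the opposite.

Step 1
Reactants: 1 (tert-butyldimethylsilyloxy)acetaldehyde; 2 isopropenylmagnesium bromide
Product: 3 1-[(tert-butyldimethylsilyl)oxy]-3-methylbut-3-en-2-ol (racemic)
Conditions: THF, −78 to 0 °C; aq. NH4Cl work-up
Reagents that add atoms: none
Why: Grignard 1,2-addition of the alkenylmagnesium reagent to the unhindered α-silyloxy aldehyde should give the allylic alcohol, whose stereocentre is erased in the next step.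

Step 2
Reactants: 3 allylic alcohol
Product: 4 1-[(tert-butyldimethylsilyl)oxy]-3-methylbut-3-en-2-one
Conditions: Dess–Martin periodinane, NaHCO3, CH2Cl2, 0 °C to rt
Reagents that add atoms: none
Why: Dess–Martin oxidation converts the secondary allylic alcohol into the enone under buffered conditions that leave the silyl ether and the 1,1-disubstituted alkene untouched.

Step 3
Reactants: 4 α-silyloxy enone
Product: 5 (1Z)-1,2-bis[(tert-butyldimethylsilyl)oxy]-3-methylbuta-1,3-diene
Conditions: TBSOTf, Et3N, CH2Cl2, 0 °C
Reagents that add atoms: tert-butyldimethylsilyl trifluoromethanesulfonate, CC(C)(C)[Si](C)(C)OS(=O)(=O)C(F)(F)F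
Why: Soft enolisation (silyl triflate and amine) can only occur at the CH2–OSi carbon, and the Z enediol bis(silyl ether) is expected because the isopropenyl group avoids the cis position next to the new C–O substituent, which places the terminal silyloxy group on the outside of the s-cis diene.

Step 4
Reactants: 5 bis(silyloxy) diene; 6 methyl vinyl ketone (but-3-en-2-one)
Product: 7 1-[(1R,2R)-2,3-bis[(tert-butyldimethylsilyl)oxy]-4-methylcyclohex-3-en-1-yl]ethan-1-one (silyloxy and acetyl groups cis)
Conditions: (S)-1-(o-tolyl)-3,3-diphenyl-tetrahydropyrrolo[1,2-c][1,3,2]oxazaborole (20 mol %), HNTf2 (18 mol %), CH2Cl2, −78 to −40 °C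
Reagents that add atoms: none
Why: The triflimide-activated oxazaborolidine coordinates the enone carbonyl and lowers its LUMO, so the electron-rich diene adds by a concerted, asynchronous, suprafacial [4+2] cycloaddition (catalytic enantioselective Diels–Alder reaction; closest known type: oxazaborolidinium-catalysed cycloadditions of silyloxy dienes with vinyl ketones and acrylates). The cyclohexene ring is closed by an intermolecular six-membered [4+2] closure in which both C–C bonds form in the same step, the bond from the diene CH2 terminus to the enone β-carbon being the more advanced. The needed regioselectivity rests on the substrate: the terminal silyloxy group and the 3-methyl group both raise the HOMO coefficient at the CH2 terminus and stabilise the developing charge as an oxocarbenium-capped tertiary allyl cation, and a terminal donor polarises a diene more strongly than the internal silyloxy group, which would direct the other way. The cis relationship between the silyloxy-bearing carbon and the acetyl-bearing carbon follows from endo approach of the acetyl group to a diene whose terminal OSi group is fixed on the outside by the Z geometry. The absolute configuration of both new centres is set by the catalyst, which blocks one face of the bound enone so that the diene adds to the Si face of its α-carbon. The ring ketone is stored as a regiodefined tetrasubstituted enol silane and the acetyl group serves as the handle for the side chain.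

Step 5
Reactants: 7 methyl ketone cycloadduct
Product: 9 1-[(1R,2R)-2,3-bis[(tert-butyldimethylsilyl)oxy]-4-methylcyclohex-3-en-1-yl]ethenyl trifluoromethanesulfonate, via the potassium enolate 8 (not isolated)
Conditions: KN(SiMe3)2, THF, −78 °C; PhNTf2, −78 to 0 °C
Reagents that add atoms: N-phenyl-bis(trifluoromethanesulfonimide), O=S(=O)(N(c1ccccc1)S(=O)(=O)C(F)(F)F)C(F)(F)F
Why: Kinetic deprotonation by the hindered amide base occurs at the acetyl CH3 rather than at the tertiary ring C–H, and O-sulfonylation of the enolate gives the 1,1-disubstituted enol triflate without touching the ring enol silane or the stereocentres.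

Step 6
Reactants: 9 enol triflate with ring enol silane
Product: 10 1-[(1R,2R)-2-[(tert-butyldimethylsilyl)oxy]-4-methyl-3-oxocyclohex-4-en-1-yl]ethenyl trifluoromethanesulfonate
Conditions: Pd(OAc)2 (10 mol %), O2 (1 atm), DMSO, 40 °C
Reagents that add atoms: none
Why: Saegusa oxidation, in which divalent palladium converts the enol silane into a palladium enolate that undergoes β-hydride elimination toward the ring CH2 to give the conjugated trisubstituted enone, while O2 reoxidises zerovalent palladium before it can insert into the enol triflate.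

Step 7
Reactants: 10 α'-silyloxy enone
Product: 11 1-[(1R,2R)-2-hydroxy-4-methyl-3-oxocyclohex-4-en-1-yl]ethenyl trifluoromethanesulfonate
Conditions: HF·pyridine, pyridine, THF, 0 °C to rt
Reagents that add atoms: none
Why: Buffered fluoride cleaves the secondary silyl ether by Si–F bond formation and leaves the enone, the enol triflate and both stereocentres unchanged.

Step 8
Reactants: 11 α'-hydroxy enone; 12 isovaleric acid (3-methylbutanoic acid)
Product: 13 (1S,6R)-3-methyl-2-oxo-6-{1-[(trifluoromethanesulfonyl)oxy]ethenyl}cyclohex-3-en-1-yl 3-methylbutanoate (ester and side-chain carbon trans)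
Conditions: PPh3, diisopropyl azodicarboxylate, THF, 0 °C to rt
Reagents that add atoms: none
Why: Mitsunobu esterification turns the carbonyl-activated secondary alcohol into an oxyphosphonium ion that isovalerate displaces with SN2 inversion, which installs the ester and converts the cis relationship left by the endo cycloaddition into the required trans one.

Step 9
Reactants: 13 α'-acyloxy enone
Product: 14 (1S,2S,6R)-2-hydroxy-3-methyl-6-{1-[(trifluoromethanesulfonyl)oxy]ethenyl}cyclohex-3-en-1-yl 3-methylbutanoate
Conditions: NaBH4, CeCl3·7H2O, MeOH, −78 °C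
Reagents that add atoms: none
Why: Luche reduction delivers hydride 1,2 and axially to the enone whose two ring substituents sit equatorial, so the new carbinol should be equatorial, trans to the neighbouring ester and cis to the side-chain carbon, while the ester and the enol triflate survive at low temperature.

Step 10
Reactants: 14 allylic alcohol
Product: 15 (1R,2R,3S,4R,6S)-2-hydroxy-1-methyl-4-{1-[(trifluoromethanesulfonyl)oxy]ethenyl}-7-oxabicyclo[4.1.0]heptan-3-yl 3-methylbutanoate
Conditions: VO(acac)2 (5 mol %), t-BuOOH (decane), CH2Cl2, 0 °C to rt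
Reagents that add atoms: tert-butyl hydroperoxide, CC(C)(C)OO
Why: In this hydroxyl-directed epoxidation the vanadium alkoxide of the allylic alcohol delivers the peroxide oxygen to the syn face of the trisubstituted ring alkene, setting both epoxide carbons cis to the carbinol and hence cis to the side chain and trans to the ester, while the electron-poor enol triflate alkene is not epoxidised.

Step 11
Reactants: 16 4-methylpent-3-en-1-ol
Product: 17 4-methylpent-3-enal
Conditions: Dess–Martin periodinane, NaHCO3, CH2Cl2, 0 °C; used directly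
Reagents that add atoms: none
Why: Buffered Dess–Martin oxidation of the primary homoallylic alcohol gives the β,γ-unsaturated aldehyde without migration of the double bond into conjugation.

Step 12
Reactants: 15 epoxy alcohol enol triflate; 17 4-methylpent-3-enal
Product: 18 (1R,2R,3S,4S,6S)-2-hydroxy-4-(3-hydroxy-6-methylhepta-1,5-dien-2-yl)-1-methyl-7-oxabicyclo[4.1.0]heptan-3-yl 3-methylbutanoate (both epimers at the side-chain carbinol)
Conditions: CrCl2 (6 equiv), NiCl2 (2 mol %), DMF, rt; aqueous work-up
Reagents that add atoms: none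
Why: In the Nozaki–Hiyama–Kishi coupling NiCl2-catalysed insertion into the enol triflate and transfer to chromium give a vinylchromium species that adds chemoselectively to the aldehyde and tolerates the free hydroxyl, the ester and the epoxide, and the epimeric carbinol is of no consequence because it is oxidised next.

Step 13
Reactants: 18 diol
Product: 19 (1S,3S,4S,6S)-1-methyl-4-(6-methyl-3-oxohepta-1,5-dien-2-yl)-2-oxo-7-oxabicyclo[4.1.0]heptan-3-yl 3-methylbutanoate
Conditions: Dess–Martin periodinane (3 equiv), NaHCO3, CH2Cl2, 0 °C to rt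
Reagents that add atoms: none
Why: Dess–Martin oxidation converts the epoxy alcohol and the side-chain allylic alcohol into ketones in one operation, and the bicarbonate buffer keeps the doubly activated CH2 of the β,γ-unsaturated ketone from isomerising and the α-acyloxy stereocentre from epimerising.

Step 14
Reactants: 19 epoxy diketone
Product: 20 (1S,3S,4S,6S)-4-[(4E)-6-hydroperoxy-6-methyl-3-oxohepta-1,4-dien-2-yl]-1-methyl-2-oxo-7-oxabicyclo[4.1.0]heptan-3-yl 3-methylbutanoate (target)
Conditions: O2, tetraphenylporphyrin (cat.), visible light, CH2Cl2, −20 °C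
Reagents that add atoms: dioxygen, O=O
Why: In this Schenck ene reaction singlet oxygen attacks the electron-rich trisubstituted alkene and abstracts one of the doubly activated allylic hydrogens next to the ketone on the more substituted side of the alkene, which moves the double bond into conjugation as the E alkene and places the hydroperoxide on the tertiary carbon, while the electron-poor 2-acyl alkene and the epoxy ketone are inert.

**Compound list**

1 | (tert-butyldimethylsilyloxy)acetaldehyde | O=CCO[Si](C)(C)C(C)(C)C | starting material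
2 | isopropenylmagnesium bromide | C=C(C)[Mg]Br | starting material
3 | 1-[(tert-butyldimethylsilyl)oxy]-3-methylbut-3-en-2-ol (racemic) | C=C(C)C(O)CO[Si](C)(C)C(C)(C)C | intermediate
4 | 1-[(tert-butyldimethylsilyl)oxy]-3-methylbut-3-en-2-one | C=C(C)C(=O)CO[Si](C)(C)C(C)(C)C | intermediate
5 | (1Z)-1,2-bis[(tert-butyldimethylsilyl)oxy]-3-methylbuta-1,3-diene | C=C(C)/C(O[Si](C)(C)C(C)(C)C)=C/O[Si](C)(C)C(C)(C)C | intermediate
6 | methyl vinyl ketone (but-3-en-2-one) | C=CC(C)=O | starting material
7 | 1-[(1R,2R)-2,3-bis[(tert-butyldimethylsilyl)oxy]-4-methylcyclohex-3-en-1-yl]ethan-1-one | CC(=O)[C@@H]1CCC(C)=C(O[Si](C)(C)C(C)(C)C)[C@@H]1O[Si](C)(C)C(C)(C)C | intermediate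
8 | potassium enolate of 7 (potassium 1-[(1R,2R)-2,3-bis[(tert-butyldimethylsilyl)oxy]-4-methylcyclohex-3-en-1-yl]ethen-1-olate) | [K+].C=C([O-])[C@@H]1CCC(C)=C(O[Si](C)(C)C(C)(C)C)[C@@H]1O[Si](C)(C)C(C)(C)C | intermediate
9 | 1-[(1R,2R)-2,3-bis[(tert-butyldimethylsilyl)oxy]-4-methylcyclohex-3-en-1-yl]ethenyl trifluoromethanesulfonate | C=C(OS(=O)(=O)C(F)(F)F)[C@@H]1CCC(C)=C(O[Si](C)(C)C(C)(C)C)[C@@H]1O[Si](C)(C)C(C)(C)C | intermediate
10 | 1-[(1R,2R)-2-[(tert-butyldimethylsilyl)oxy]-4-methyl-3-oxocyclohex-4-en-1-yl]ethenyl trifluoromethanesulfonate | C=C(OS(=O)(=O)C(F)(F)F)[C@@H]1CC=C(C)C(=O)[C@@H]1O[Si](C)(C)C(C)(C)C | intermediate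
11 | 1-[(1R,2R)-2-hydroxy-4-methyl-3-oxocyclohex-4-en-1-yl]ethenyl trifluoromethanesulfonate | C=C(OS(=O)(=O)C(F)(F)F)[C@@H]1CC=C(C)C(=O)[C@@H]1O | intermediate
12 | isovaleric acid (3-methylbutanoic acid) | CC(C)CC(=O)O | starting material
13 | (1S,6R)-3-methyl-2-oxo-6-{1-[(trifluoromethanesulfonyl)oxy]ethenyl}cyclohex-3-en-1-yl 3-methylbutanoate | C=C(OS(=O)(=O)C(F)(F)F)[C@@H]1CC=C(C)C(=O)[C@H]1OC(=O)CC(C)C | intermediate
14 | (1S,2S,6R)-2-hydroxy-3-methyl-6-{1-[(trifluoromethanesulfonyl)oxy]ethenyl}cyclohex-3-en-1-yl 3-methylbutanoate | C=C(OS(=O)(=O)C(F)(F)F)[C@@H]1CC=C(C)[C@H](O)[C@H]1OC(=O)CC(C)C | intermediate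
15 | (1R,2R,3S,4R,6S)-2-hydroxy-1-methyl-4-{1-[(trifluoromethanesulfonyl)oxy]ethenyl}-7-oxabicyclo[4.1.0]heptan-3-yl 3-methylbutanoate | C=C(OS(=O)(=O)C(F)(F)F)[C@@H]1C[C@@H]2O[C@]2(C)[C@H](O)[C@H]1OC(=O)CC(C)C | intermediate
16 | 4-methylpent-3-en-1-ol | CC(C)=CCCO | starting material
17 | 4-methylpent-3-enal | CC(C)=CCC=O | intermediate
18 | (1R,2R,3S,4S,6S)-2-hydroxy-4-(3-hydroxy-6-methylhepta-1,5-dien-2-yl)-1-methyl-7-oxabicyclo[4.1.0]heptan-3-yl 3-methylbutanoate (epimers at the side-chain carbinol) | CC(C)=CCC(O)C(=C)[C@@H]1C[C@@H]2O[C@]2(C)[C@H](O)[C@H]1OC(=O)CC(C)C | intermediate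
19 | (1S,3S,4S,6S)-1-methyl-4-(6-methyl-3-oxohepta-1,5-dien-2-yl)-2-oxo-7-oxabicyclo[4.1.0]heptan-3-yl 3-methylbutanoate | CC(C)=CCC(=O)C(=C)[C@@H]1C[C@@H]2O[C@]2(C)C(=O)[C@H]1OC(=O)CC(C)C | intermediate
20 | (1S,3S,4S,6S)-4-[(4E)-6-hydroperoxy-6-methyl-3-oxohepta-1,4-dien-2-yl]-1-methyl-2-oxo-7-oxabicyclo[4.1.0]heptan-3-yl 3-methylbutanoate | C=C(C(=O)/C=C/C(C)(C)OO)[C@@H]1C[C@@H]2O[C@]2(C)C(=O)[C@H]1OC(=O)CC(C)C | target

Total step count: 14. Longest linear sequence: 13 steps (steps 1 to 10 and 12 to 14).

**Steps most likely to fail**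

Step 4. The strongly acidic catalyst may desilylate the bis(enol silane) or divert the reaction into an open-chain Mukaiyama–Michael addition, and regiochemical or facial control may then be lost. The fallback sets out from diene 5 and returns at 7. Diene 5 is combined with commercial 3-acryloyl-1,3-oxazolidin-2-one under the milder, two-point-binding Cu(SbF6)2 complex of (R,R)-tert-butyl-bis(oxazoline) (10 mol %, CH2Cl2, −40 °C; ligand antipode chosen for the same facial sense) to give the cis N-acyloxazolidinone cycloadduct 3-{[(1R,2R)-2,3-bis[(tert-butyldimethylsilyl)oxy]-4-methylcyclohex-3-en-1-yl]carbonyl}-1,3-oxazolidin-2-one F1. Me3Al and MeNH(OMe)·HCl (CH2Cl2, 0 °C) exchange the oxazolidinone for the amide (1R,2R)-2,3-bis[(tert-butyldimethylsilyl)oxy]-N-methoxy-N,4-dimethylcyclohex-3-ene-1-carboxamide F2, and MeMgBr (THF, −20 °C, aq. NH4Cl work-up) converts this into methyl ketone 7.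

Step 8. The activated, axial oxyphosphonium group may undergo anti elimination toward the side-chain carbon followed by tautomerisation to a phenol, or the ester may form with retention through an acyloxyphosphonium pathway. The fallback sets out from 10 and returns at 13 without any substitution at the carbinol carbon. The silyl ether 10 is equilibrated with catalytic DBU (toluene, rt) through its cross-conjugated dienolate to the more stable trans diequatorial isomer 1-[(1R,2S)-2-[(tert-butyldimethylsilyl)oxy]-4-methyl-3-oxocyclohex-4-en-1-yl]ethenyl trifluoromethanesulfonate F3. HF·pyridine then frees the trans alcohol 1-[(1R,2S)-2-hydroxy-4-methyl-3-oxocyclohex-4-en-1-yl]ethenyl trifluoromethanesulfonate F4, and acylation with isovaleryl chloride (pyridine, cat. DMAP, CH2Cl2, 0 °C) gives 13 with retention.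

Step 14. Hydrogen abstraction from the geminal methyl groups may compete and give the secondary hydroperoxide regioisomer, or the β,γ-double bond may migrate before oxygenation. The fallback sets out from 15 and returns at 20, bringing the peroxide in as a preformed, protected unit:

- Nozaki–Hiyama–Kishi coupling of 15 with acrolein (CrCl2, cat. NiCl2, DMF) gives the vinyl carbinol (1R,2R,3S,4S,6S)-2-hydroxy-4-(3-hydroxypenta-1,4-dien-2-yl)-1-methyl-7-oxabicyclo[4.1.0]heptan-3-yl 3-methylbutanoate F5.
- Buffered Dess–Martin oxidation gives the divinyl ketone (1S,3S,4S,6S)-1-methyl-2-oxo-4-(3-oxopenta-1,4-dien-2-yl)-7-oxabicyclo[4.1.0]heptan-3-yl 3-methylbutanoate F6.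
- Separately, commercial 2-methylbut-3-en-2-ol is converted with 50 % H2O2 and cat. H2SO4 into 2-methylbut-3-en-2-yl hydroperoxide F7, which is capped with 2-methoxypropene (cat. pyridinium p-toluenesulfonate) as the peroxyketal 3-[(2-methoxypropan-2-yl)peroxy]-3-methylbut-1-ene F8.
- Cross-metathesis of F6 with F8 (second-generation Hoveyda–Grubbs catalyst, CH2Cl2, 40 °C) occurs at the monosubstituted vinyl ketone and gives the E enone (1S,3S,4S,6S)-4-{(4E)-6-[(2-methoxypropan-2-yl)peroxy]-6-methyl-3-oxohepta-1,4-dien-2-yl}-1-methyl-2-oxo-7-oxabicyclo[4.1.0]heptan-3-yl 3-methylbutanoate F9.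
- Mild hydrolysis (AcOH, THF, H2O, rt) releases the hydroperoxide 20.

Further compounds
F1 | step 4 | 3-{[(1R,2R)-2,3-bis[(tert-butyldimethylsilyl)oxy]-4-methylcyclohex-3-en-1-yl]carbonyl}-1,3-oxazolidin-2-one | O=C([C@@H]1CCC(C)=C(O[Si](C)(C)C(C)(C)C)[C@@H]1O[Si](C)(C)C(C)(C)C)N1CCOC1=O
F2 | step 4 | (1R,2R)-2,3-bis[(tert-butyldimethylsilyl)oxy]-N-methoxy-N,4-dimethylcyclohex-3-ene-1-carboxamide | CON(C)C(=O)[C@@H]1CCC(C)=C(O[Si](C)(C)C(C)(C)C)[C@@H]1O[Si](C)(C)C(C)(C)C
F3 | step 8 | 1-[(1R,2S)-2-[(tert-butyldimethylsilyl)oxy]-4-methyl-3-oxocyclohex-4-en-1-yl]ethenyl trifluoromethanesulfonate | C=C(OS(=O)(=O)C(F)(F)F)[C@@H]1CC=C(C)C(=O)[C@H]1O[Si](C)(C)C(C)(C)C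
F4 | step 8 | 1-[(1R,2S)-2-hydroxy-4-methyl-3-oxocyclohex-4-en-1-yl]ethenyl trifluoromethanesulfonate | C=C(OS(=O)(=O)C(F)(F)F)[C@@H]1CC=C(C)C(=O)[C@H]1O
F5 | step 14 | (1R,2R,3S,4S,6S)-2-hydroxy-4-(3-hydroxypenta-1,4-dien-2-yl)-1-methyl-7-oxabicyclo[4.1.0]heptan-3-yl 3-methylbutanoate (carbinol epimers) | C=CC(O)C(=C)[C@@H]1C[C@@H]2O[C@]2(C)[C@H](O)[C@H]1OC(=O)CC(C)C
F6 | step 14 | (1S,3S,4S,6S)-1-methyl-2-oxo-4-(3-oxopenta-1,4-dien-2-yl)-7-oxabicyclo[4.1.0]heptan-3-yl 3-methylbutanoate | C=CC(=O)C(=C)[C@@H]1C[C@@H]2O[C@]2(C)C(=O)[C@H]1OC(=O)CC(C)C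
F7 | step 14 | 2-methylbut-3-en-2-yl hydroperoxide | C=CC(C)(C)OO
F8 | step 14 | 3-[(2-methoxypropan-2-yl)peroxy]-3-methylbut-1-ene | C=CC(C)(C)OOC(C)(C)OC
F9 | step 14 | (1S,3S,4S,6S)-4-{(4E)-6-[(2-methoxypropan-2-yl)peroxy]-6-methyl-3-oxohepta-1,4-dien-2-yl}-1-methyl-2-oxo-7-oxabicyclo[4.1.0]heptan-3-yl 3-methylbutanoate | COC(C)(C)OOC(C)(C)/C=C/C(=O)C(=C)[C@@H]1C[C@@H]2O[C@]2(C)C(=O)[C@H]1OC(=O)CC(C)C
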